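The numbers stand for no real mixture; the run is a simulation.

J held in J2 cannot work on X, so in this flask the catalyst doing the work shrinks while the work goes on, and the question is how much of it is still free when 10% of the X has been converted.

X 0.40 M; G 0.480 M; J 0.48 mM

    L → Q (k1 = 0.0019 min⁻¹)
    J + J ⇌ J2 (K2 = 3.1 × 10⁵ L mol⁻¹, k2 = 3.0 L mol⁻¹ min⁻¹)
    G + J + L → J + D (k3 = 22 L² mol⁻² min⁻¹)
    X + J ⇌ J + L (K4 = 4.1, k4 = 1.6 L mol⁻¹ min⁻¹)

- the form that holds most of the catalyst when 10% of the X are converted (J2 / J)
- its share of the catalyst then
- apparent order in G when 10% of the X are converted (percent change of the rate of making D for one percent more G charged)
- apparent order in J when 10% of the X are converted (percent change of the rate of making D for one percent more J charged)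
- factor on the rate of making D when 10% of the X are converted if G is charged twice over

- two of one species on the left: rate k times its square, two consumed each time
- a form made of two catalysts counts as two
- charge of X (flask): 0.40 M

We reckon with what is left: x is the fraction of the X charge left, and f the fraction of the J charge still free. Take the main step first, X passing into L on J, with f held at one. The logarithm of x then falls steadily at 0.0461 h⁻¹, and x reaches 90.0% after 2.29 h.

Now add the pairing of J into J2. Two J go each time, so the logarithm of f falls in step with free J, at twice k2 times free J, while the logarithm of x falls at k4 times that same free J. The ratio of the two falls is therefore a fixed number, 0.267, the rate constant of X's step over twice that of the pairing, which we call the catalyst exponent: with the two back steps set aside, the fraction of X left is the fraction of J left raised to this power.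

So x at 90.0% means f at 67.4%, and J holds more of the catalyst than J2. With free J falling as one over one plus time over 5.79 h, that point comes at 2.80 h, later than the main step alone gave.

Then come the rest. The steps that lead on from L, to D and to Q, use up no J, so they leave f as it was. The return of L to X is at most 2.71% of the forward step at that point, and the splitting of J2 is 0.242% of the pairing, so we keep our figure. The orders and the doubling we do not reckon by hand.

The forecast says J at 67%, where we have 67.4%, on the ground that “the catalyst has not reached its J2-rich equilibrium”. It adds orders of 0.71 in G and 1.15 in J, and a factor of 1.52 on doubling G.

The flask gives J at 67.1% after 2.84 h, with orders of 0.71 in G and 1.1 in J and a factor of 1.53. That majority passes in this flask: at 8.00 h J is down to 42.1% of the catalyst, and J2, outside the working round, holds more at 57.9%. Raised to the catalyst exponent, that J reading gives 79.4% of the X left, and the flask then holds 79.6%.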